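The numbers in the tables come from a simulation on assumed constants; the scatter is artificial.

A racemate cannot drift away from equal hands by itself: with nothing handed at work, the excess e of right-handed substrate over left-handed substrate among what is left stays at zero, and that zero is my scale.

common to all: left-handed substrate 0.10 M; right-handed substrate 0.10 M; free catalyst 10 mM; racemization catalyst 0.13 mM; impurity 19 µM
- south-west: partner 0.17 M; run made earlier
- south: partner 0.62 M; run made earlier
- dawn: partner 0.250 M; time 12 min
- autumn: partner 0.800 M; time 12 min

- south-west (time / min: right-handed substrate / %, left-handed substrate / %, left-handed product / %): 1.00: 42, 41, 9; 2.00: 36, 33, 19; 5.00: 27, 25, 31; 12.0: 16, 14, 39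
- south (time / min: right-handed substrate / %, left-handed substrate / %, left-handed product / %): 1.50: 23, 14, 35; 4.00: 10, 3, 51; 8.00: 2, 2, 55; 12.0: 0, 0, 55

(readings scatter by 1.5 percentage points)

- free catalyst is single-handed; left-handed substrate and right-handed substrate are mirror images of each other, charged as a racemate, each of them at the stated concentration
- what was read earlier has a scatter of 1.5 percentage points, one standard deviation
- reactions considered so far: racemization catalyst + impurity -> spent catalyst; partner + free catalyst + left-handed substrate -> free catalyst + left-handed product; partner <-> dormant form; left-handed substrate + racemization catalyst <-> right-handed substrate + racemization catalyst; partner + free catalyst + right-handed substrate -> free catalyst + right-handed product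
- an excess is below zero if the other one leads

- which of the two ends with the higher excess of right-handed substrate over left-handed substrate among what is left of the two ("neither" if they lie within 2 percentage points) (dawn / autumn / neither)
- excess of right-handed substrate over left-handed substrate among what is left of the two at the end, dawn
- excess of right-handed substrate over left-handed substrate among what is left of the two at the end, autumn

What moves e off zero? The single-handed free catalyst takes one hand faster, and the left-handed substrate reads lower. I take that widening to go with partner, while racemization closes the gap in proportion to e. At the balance, e divided by one minus e squared equals a constant times c(partner), where c(partner) is partner not yet consumed, dormant form included.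

What is the constant? In south-west, from 2.00 min on, I sum the excesses and divide by the summed c(partner) from the mass balance, which gives 0.701 M⁻¹. This is the tilt g, the excess held per molar of unconsumed partner, the balance constant of a dynamic kinetic resolution. It holds for these charges of free catalyst, racemization catalyst and impurity, which the flasks share.

Why not use south? At 4.00 min its residue is 13.0 %, and each reading scatters by 1.5 percentage points, so its excess is too loose.

Isn't the excess of a vanishing residue meaningless? No: the two hands fall together at a held ratio, so e survives. South read 0 % of right-handed substrate at 12.0 min, and autumn has more partner, so I count autumn's substrates as consumed. That leaves c(partner) at 0.600 M, and the balance gives 36.5 %.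

And dawn? It has more partner than south-west, so I expect less substrate left than south-west's 30.0 %. Then I place c(partner) between 0.0500 M and 0.110 M, and I commit to the middle, 5.61 %.

The forecast, which differs from my reckoning, names autumn, with 12 % for dawn and 50 % for autumn, since the excess “tracks the free partner level”.

The flask gives autumn, with 6.40 % for dawn and 36.6 % for autumn.

    racemization catalyst + impurity → spent catalyst (k = 28000 M⁻¹ s⁻¹)
    partner + free catalyst + left-handed substrate → free catalyst + left-handed product (k = 2.90 M⁻² s⁻¹)
    partner ⇌ dormant form (K = 0.130, k = 0.00660 s⁻¹)
    left-handed substrate + racemization catalyst ⇌ right-handed substrate + racemization catalyst, rate k4*[racemization catalyst]*[left-handed substrate] forward; the back reaction follows from the equilibrium constant (k = 34.0 M⁻¹ s⁻¹)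
    partner + free catalyst + right-handed substrate → free catalyst + right-handed product (k = 1.70 M⁻² s⁻¹)

Autumn stands above dawn because of its larger charge of partner: with that difference taken away, so that autumn holds dawn's charge of partner, it ends at 6.40 % in place of 36.6 %. In dawn at 12.0 min, partner and dormant form together stand at 0.0820 M, which the tilt turns into 5.75 % against 6.40 %. The neighbour of autumn with 2.0 M of partner keeps c(partner) at 1.80 M, which the tilt turns into 67.9 %, and that flask ends at 68.0 %.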